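The rate constants were drawn at random within sensible limits; the rest is arithmetic.

Whatever else happens in these flasks, Z and D.Z together stay at 3.90 µM, because step 2 gives back each Z that step 1 takes and, in the steady tanks, the feed brings in as much catalyst as the outlet carries off, so you can count the catalyst as a fixed crew.

| setting | epsilon | beta | alpha | gamma |
|---|---|---|---|---|
| D | 5.0 mM (fed, over 1.50 s) | 5.0 mM | 5.0 mM | 5.0 mM |
| Z | 0.078 mol% | 0.078 mol% | 0.078 mol% | 0.078 mol% |
| time | 1.5 s |  | 1.5 s |  |
| remark | all but D at the start; D goes in evenly over 1.50 s, the run ends at 1.5 s | a single well-mixed tank run continuously and read at steady state, 7.50 s in it on average | a closed flask charged with all of it at once and left for 1.5 s | one stirred flow tank at steady state, fed with the mixture as stated, mean residence time 1.5 s |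

    D + Z → D.Z (k1 = 1.6 × 10⁶ M⁻¹ s⁻¹)
    D.Z → Z + J (k2 = 810 s⁻¹)
    D + J ⇌ D.J, settled at all times (K3 = 340 M⁻¹)

- a species is counted by the D in it: one D.J counts as two
- amounts and yields of J count D.J too
- the stated concentrations are those of everything mixed, before any reaction; amounts are the same in each set-up
- the feed brings no volume worth counting
- in an amount of J, one D.J counts as one J
- run time (epsilon): 1.5 s

* the set-up with the highest amount of J at the outlet or at the end, in percent of the D put in ("none" if the first two lie within 2 percentage points) (epsilon / beta / alpha / gamma / none)
* amount of J at the outlet or at the end, in percent of the D put in, epsilon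
* amount of J at the outlet or at the end, in percent of the D put in, beta
* amount of J at the outlet or at the end, in percent of the D put in, alpha
* amount of J at the outlet or at the end, in percent of the D put in, gamma

At first sight the job looks over at once: with Z held at its charge, step 1 alone would halve D in 0.111 s, far less than the 1.5 s of closed flask alpha. But Z doesn't stay free, because at the charged D step 1 catches a free Z in 0.125 ms and step 2 needs 1.23 ms to release it, so step 2 is the rate-limiting step and D.Z, the resting state, starts with 90.8% of the catalyst.

A better estimate is therefore a ceiling of 3.16 mM s⁻¹ on the making of J, and the whole charge divided by that ceiling is the clearing time, 1.58 s. The 1.5 s of flask alpha is 94.9% of it, so J in alpha can stand at most at that share of the D charge. But the making of J runs near the ceiling only while free D stands well above 0.506 mM, the level at which Z and D.Z are equal. Even without D.J, reaching 90.0% in alpha takes 1.79 s, longer than alpha has, so I put alpha below that figure.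

A steady tank obeys a plain rule: the share of D converted equals the mean stay divided by the clearing time, times the share of catalyst busy at outlet D. Counted with the D held in D.J, the level 0.506 mM rises to as much as 1.37 mM when free J stands at the whole D charge. Between these two levels, the rule gives beta 93.3% to 97.4% and gamma 57.6% to 70.5%. In epsilon the feed of 3.33 mM s⁻¹ only just tops the ceiling, yet the catalyst starts without D, so I expect less than alpha and commit to no figure.

The forecast named beta as best at 93.7%, with 74% for alpha, 63.3% for gamma and 58.5% for epsilon, holding that “The 7.5 s tank wins simply because it gives five times the time”.

The simulation puts beta highest at 93.7%, with 74.0% in alpha, 63.3% in gamma and 57.2% in epsilon. Flask alpha had 0.949 clearing times and ended with free D at 12.8% of its charge, whereas tank beta gives D 4.74 clearing times on average and reads 2.50% at its outlet, or 0.125 mM, well below 0.506 mM. At that reading 19.8% of the catalyst in beta is busy, and the tank rule turns this into 93.7% converted.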